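**Retrosynthetic overview**

- The target is taken back to 5,8-dihydroxy-3,7,2',4'-tetramethoxyflavone; the last step methylates the 8-hydroxyl only, the chelated 5-hydroxyl staying free.
- Key disconnection O1–C8a. In ring A the C5–OH and the C8 oxygen are para to each other, so ring A is a 2-acylhydroquinone in disguise. Its quinone accepts the enol oxygen of a 2-methoxy-1,3-diketone at the carbon that becomes C8a, which closes ring C.
- The hydroquinone diketone comes from C-aroylation of a bis-benzyl-protected α-methoxy ketone with 2,4-dimethoxybenzoyl chloride, followed by neutral hydrogenolysis.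
- The ketone comes from acylation of 2-methoxyhydroquinone with methoxyacetic acid, para to the methoxy group, then benzylation of both phenols with two equivalents of benzyl bromide.
- Rings A and B are bought; ring C (the pyranone) is the only ring formed, in the key step.

Key step: step 5

Assumption: the 2-methoxy-1,3-diketones of the route are racemic and enolisable (the debenzylated one is also in ring–chain equilibrium with its hemiketal); each is drawn and named as the diketo form and used as the tautomeric mixture.

**Step 1**
Reactants: 1 2-methoxyhydroquinone; 2 methoxyacetic acid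
Product: 3 1-(2,5-dihydroxy-4-methoxyphenyl)-2-methoxyethan-1-one
Conditions: BF3·OEt2 (solvent), 85 °C, Ar; then aq. NaOAc
Reagents that add atoms: none
Why: BF3-promoted Friedel–Crafts acylation of a phenol by a carboxylic acid (Fries-type ortho-acylation) should occur at C5 of 1, the only position that is ortho to a hydroxyl, para to the methoxy group and not flanked by two substituents, the same site at which this quinol is known to be acetylated.

**Step 2**
Reactants: 3 1-(2,5-dihydroxy-4-methoxyphenyl)-2-methoxyethan-1-one; 4 benzyl bromide
Product: 5 1-[2,5-bis(benzyloxy)-4-methoxyphenyl]-2-methoxyethan-1-one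
Conditions: BnBr (2.5 equiv), K2CO3 (3 equiv), KI (cat.), DMF, 65 °C, Ar
Reagents that add atoms: benzyl bromide (second equivalent of 4), BrCc1ccccc1
Why: Double Williamson etherification in which one molecule of 4 is consumed at each phenol, the hydrogen-bonded ortho-hydroxyl needing the warm DMF and the excess of 4, while carbonate should not C-benzylate the α-methoxy ketone and the inert atmosphere keeps the quinol from air oxidation.

**Step 3**
Reactants: 5 1-[2,5-bis(benzyloxy)-4-methoxyphenyl]-2-methoxyethan-1-one; 6 2,4-dimethoxybenzoyl chloride
Product: 7 1-[2,5-bis(benzyloxy)-4-methoxyphenyl]-3-(2,4-dimethoxyphenyl)-2-methoxypropane-1,3-dione (racemic)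
Conditions: LiN(SiMe3)2 (2.1 equiv), THF–toluene, −78 °C; then 6, −78 → 0 °C; aq. NH4Cl
Reagents that add atoms: none
Why: Claisen-type C-acylation of the preformed lithium enolate by an aroyl chloride, in which the second equivalent of base deprotonates the diketone as it forms so that no enolate is lost to proton transfer and no second acylation occurs, and the weakly polar medium favours C- over O-acylation; the new C2 centre is enolisable, hence racemic, and is erased in step 5.

**Step 4**
Reactants: 7 1-[2,5-bis(benzyloxy)-4-methoxyphenyl]-3-(2,4-dimethoxyphenyl)-2-methoxypropane-1,3-dione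
Product: 8 1-(2,5-dihydroxy-4-methoxyphenyl)-3-(2,4-dimethoxyphenyl)-2-methoxypropane-1,3-dione (racemic)
Conditions: H2 (1 atm), 10% Pd/C, EtOAc, rt
Reagents that add atoms: none
Why: Hydrogenolysis of both aryl benzyl ethers over Pd/C under neutral conditions frees the quinol without acid or base, so the ortho-hydroxy diketone is not cyclodehydrated, and the aryl ketones and methyl ethers should survive at 1 atm; 8 is filtered under argon and used at once.

**Step 5**
Reactants: 8 1-(2,5-dihydroxy-4-methoxyphenyl)-3-(2,4-dimethoxyphenyl)-2-methoxypropane-1,3-dione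
Product: 11 5,8-dihydroxy-3,7,2',4'-tetramethoxyflavone, via acylquinone 9 (not isolated), via flavonequinone 10 (not isolated)
Conditions: Ag2O (3 equiv), Na2SO4, CH2Cl2, rt, dark, Ar; then aq. Na2S2O4/EtOAc
Reagents that add atoms: none
Why: Ag2O dehydrogenates the quinol of 8 to acylquinone 9, whose ring carbon C3 (the future C8a) is β to the C1 ring carbonyl and to the side-chain ketone; the oxygen of the enol formed toward the ring B carbonyl adds there and a proton shift re-aromatises ring A to the 5,8-quinol, which surplus oxidant takes on to quinone 10 and the dithionite wash returns as 11. The closest known reaction type is the oxa-Michael addition of alcohols and phenols to 2-acyl-1,4-benzoquinones made by quinol oxidation, including intramolecular closures of hydroxyaroyl quinones to xanthone-type pyranones. Ring C closes in a 6-endo-trig mode on the C2=C3 bond of the quinone; no stereocentre is formed and the racemic C2 of the diketone becomes sp2. The selectivity needed is regiochemical: O1 must bond to C8a and must not be the ring A oxygen ortho to the ketone; this is secured because that oxygen is a quinone carbonyl during closure (it ends as the chelated 5-OH), because 1,2-addition of the enol oxygen to that carbonyl is reversible while the conjugate addition is made irreversible by aromatisation, and because C-attack by the diketone would need a four-membered ring. Neutral, dry conditions keep the acid-catalysed cyclodehydration of 8 (which would lead to the 6-hydroxy isomer series) and hydration of 9 from intervening. More than two equivalents of oxidant are used on purpose, since 9 would otherwise oxidise the more electron-rich product and the reaction would stall at half conversion.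

**Step 6**
Reactants: 11 5,8-dihydroxy-3,7,2',4'-tetramethoxyflavone
Product: 12 5-hydroxy-3,7,8,2',4'-pentamethoxyflavone
Conditions: MeI (1.05 equiv), K2CO3, acetone, 40 °C, Ar
Reagents that add atoms: iodomethane, CI
Why: Williamson O-methylation with one equivalent of MeI should go at the free 8-hydroxyl alone, because the 5-hydroxyl is held in a hydrogen bond to the C4 carbonyl and is far less acidic and nucleophilic, and argon prevents base-promoted oxidation of the quinol.

**Compound list**

1 | 2-methoxyhydroquinone (2-methoxybenzene-1,4-diol) | COc1cc(O)ccc1O | starting material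
2 | methoxyacetic acid | COCC(=O)O | starting material
3 | 1-(2,5-dihydroxy-4-methoxyphenyl)-2-methoxyethan-1-one | COCC(=O)c1cc(O)c(OC)cc1O | intermediate
4 | benzyl bromide | BrCc1ccccc1 | starting material
5 | 1-[2,5-bis(benzyloxy)-4-methoxyphenyl]-2-methoxyethan-1-one | COCC(=O)c1cc(OCc2ccccc2)c(OC)cc1OCc1ccccc1 | intermediate
6 | 2,4-dimethoxybenzoyl chloride | COc1ccc(C(=O)Cl)c(OC)c1 | starting material
7 | 1-[2,5-bis(benzyloxy)-4-methoxyphenyl]-3-(2,4-dimethoxyphenyl)-2-methoxypropane-1,3-dione (racemic, enolisable) | COc1ccc(C(=O)C(OC)C(=O)c2cc(OCc3ccccc3)c(OC)cc2OCc2ccccc2)c(OC)c1 | intermediate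
8 | 1-(2,5-dihydroxy-4-methoxyphenyl)-3-(2,4-dimethoxyphenyl)-2-methoxypropane-1,3-dione (racemic, enolisable) | COc1ccc(C(=O)C(OC)C(=O)c2cc(O)c(OC)cc2O)c(OC)c1 | intermediate
9 | 2-[3-(2,4-dimethoxyphenyl)-2-methoxy-3-oxopropanoyl]-5-methoxy-1,4-benzoquinone (acylquinone; racemic, enolisable) | COc1ccc(C(=O)C(OC)C(=O)C2=CC(=O)C(OC)=CC2=O)c(OC)c1 | intermediate
10 | 2-(2,4-dimethoxyphenyl)-3,7-dimethoxy-4H-chromene-4,5,8-trione (flavonequinone) | COc1ccc(C2=C(OC)C(=O)C3=C(O2)C(=O)C(OC)=CC3=O)c(OC)c1 | intermediate
11 | 5,8-dihydroxy-3,7,2',4'-tetramethoxyflavone | COc1ccc(-c2oc3c(O)c(OC)cc(O)c3c(=O)c2OC)c(OC)c1 | intermediate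
12 | 5-hydroxy-3,7,8,2',4'-pentamethoxyflavone | COc1ccc(-c2oc3c(OC)c(OC)cc(O)c3c(=O)c2OC)c(OC)c1 | target

**Total step count:** 6
**Longest linear sequence:** 6 steps (from 1)

**Steps most likely to fail**

Step 5. The ortho-hydroxy diketone may cyclodehydrate through the ring A phenol before oxidation is complete. The acylquinone may be captured by water or by a second molecule. The internally hydrogen-bonded enol may add too slowly. The fallback uses conventional ring C closure followed by para-hydroxylation of ring A, all known chemistry. It sets out from acid chloride 6 and comes back to the route at 11. Commercial 2-methoxy-1-(2,4,6-trihydroxyphenyl)ethan-1-one is converted to its lithium polyanion (LiN(SiMe3)2, 5 equiv, THF, −78 °C) and C-aroylated with 6 to give 1-(2,4,6-trihydroxyphenyl)-3-(2,4-dimethoxyphenyl)-2-methoxypropane-1,3-dione F1. Cyclodehydration (H2SO4 cat., AcOH, 95 °C) should give 5,7-dihydroxy-3,2',4'-trimethoxyflavone F2; ring A is symmetric here, so only one flavone can form. Methylation of the non-chelated 7-hydroxyl (MeI 1 equiv, K2CO3, acetone) should give 5-hydroxy-3,7,2',4'-tetramethoxyflavone F3. Elbs persulfate oxidation (K2S2O8, aq. KOH–pyridine, 10 °C) places a sulfate para to the 5-hydroxyl, giving potassium 5-hydroxy-3,7,2',4'-tetramethoxyflavon-8-yl sulfate F4. Hydrolysis of F4 (aq. HCl, Na2SO3, 80 °C) gives 11, and step 6 follows unchanged.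

Step 3. The enolate may be acylated on oxygen, proton transfer between enolate and product may stall conversion, or the ketone may self-condense. The fallback replaces acylation by aldol addition and oxidation; it sets out from 5 and comes back at 7. The lithium enolate of 5 (LiN(SiMe3)2, THF, −78 °C) is added to commercial 2,4-dimethoxybenzaldehyde to give 1-[2,5-bis(benzyloxy)-4-methoxyphenyl]-3-(2,4-dimethoxyphenyl)-3-hydroxy-2-methoxypropan-1-one F5 as a mixture of racemic diastereomers. Oxidation of the benzylic alcohol with Dess–Martin periodinane (NaHCO3, CH2Cl2, rt) should give 7; both stereocentres of F5 are lost or enolisable, so the mixture is used as such.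

Step 1. The α-alkoxy acid may stop at O-acylation without migration to carbon, may acylate ortho to the other hydroxyl, or the quinol may be lost to oxidation at 85 °C. The fallback fixes the site by halogenation and builds the ketone from an aryllithium; it sets out from 1 and 4 and comes back at 5, bypassing 3. Benzylation of both hydroxyls of 1 with two equivalents of 4 (K2CO3, DMF, 60 °C, Ar) gives 1,4-bis(benzyloxy)-2-methoxybenzene F6. Bromination with NBS (MeCN, 0 °C) should go para to the methoxy group to give 1,4-bis(benzyloxy)-2-bromo-5-methoxybenzene F7. Bromine–lithium exchange (n-BuLi, THF, −78 °C) gives [2,5-bis(benzyloxy)-4-methoxyphenyl]lithium F8, which is acylated by the Weinreb amide N,2-dimethoxy-N-methylacetamide and quenched with aq. NH4Cl to give 5.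

**Further compounds**

F1 | step 5 | 1-(2,4,6-trihydroxyphenyl)-3-(2,4-dimethoxyphenyl)-2-methoxypropane-1,3-dione (racemic, enolisable) | COc1ccc(C(=O)C(OC)C(=O)c2c(O)cc(O)cc2O)c(OC)c1
F2 | step 5 | 5,7-dihydroxy-3,2',4'-trimethoxyflavone | COc1ccc(-c2oc3cc(O)cc(O)c3c(=O)c2OC)c(OC)c1
F3 | step 5 | 5-hydroxy-3,7,2',4'-tetramethoxyflavone | COc1ccc(-c2oc3cc(OC)cc(O)c3c(=O)c2OC)c(OC)c1
F4 | step 5 | potassium 5-hydroxy-3,7,2',4'-tetramethoxyflavon-8-yl sulfate | COc1ccc(-c2oc3c(OS(=O)(=O)[O-])c(OC)cc(O)c3c(=O)c2OC)c(OC)c1.[K+]
F5 | step 3 | 1-[2,5-bis(benzyloxy)-4-methoxyphenyl]-3-(2,4-dimethoxyphenyl)-3-hydroxy-2-methoxypropan-1-one (mixture of racemic diastereomers) | COc1ccc(C(O)C(OC)C(=O)c2cc(OCc3ccccc3)c(OC)cc2OCc2ccccc2)c(OC)c1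
F6 | step 1 | 1,4-bis(benzyloxy)-2-methoxybenzene | COc1cc(OCc2ccccc2)ccc1OCc1ccccc1
F7 | step 1 | 1,4-bis(benzyloxy)-2-bromo-5-methoxybenzene | COc1cc(OCc2ccccc2)c(Br)cc1OCc1ccccc1
F8 | step 1 | [2,5-bis(benzyloxy)-4-methoxyphenyl]lithium | COc1cc(OCc2ccccc2)c([Li])cc1OCc1ccccc1
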